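(The earlier runs and the new flask come from a simulation for an exercise, and the scatter is random.)

The molar-minute of nucleophile is the unit I reckon in: one molar of nucleophile, as charged, standing for one minute, and I call the total a flask receives its dose. The decision is whether birch's extra nucleophile is worth charging over maple's.

common to all: electrophile 0.27 M
- Friday's: nucleophile 0.57 M; run made earlier
- Monday's: nucleophile 0.94 M; run made earlier
- maple: nucleophile 0.410 M; time 4.0 h
- birch: nucleophile 0.810 M; time 4.0 h

| run | time / min | electrophile / % | target / % |
|---|---|---|---|
| Friday's | 10.0 | 98 | 3 |
| Friday's | 20.0 | 95 | 5 |
| Friday's | 50.0 | 87 | 7 |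
| Friday's | 120 | 78 | 21 |
| Monday's | 30.0 | 86 | 11 |
| Monday's | 60.0 | 79 | 16 |
| Monday's | 90.0 | 73 | 23 |
| Monday's | 120 | 66 | 27 |

(scatter of a reading: 1.5 percentage points)

- part of the electrophile that has reacted at the end, maple
- part of the electrophile that has reacted at the end, birch
- what raising the concentration of nucleophile from its lowest to its highest value here does to the part of the electrophile that has reacted (changes below 5 percentage points count as none) (it rises / it falls / no change)

- the earlier runs were read with a standard deviation of 1.5 percentage points

At its last reading, Friday's run has 78 % of its electrophile left after a dose of 68.4 M·min, and Monday's has 66 % after 113 M·min. I take the natural logarithm of one over the fraction left and divide it by the dose. This is a pseudo-first-order constant per unit of nucleophile charged, and I call it the bite. If the loss is first order in nucleophile and the nucleophile stands near its charge, the two runs bite alike, so a ratio of one is the zero of my scale. Monday's over Friday's reads 1.01, from readings carrying 1.5 points each. Pooled, the bite reads 0.00366 M⁻¹ min⁻¹.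

| flask | dose | fraction left | fraction reacted |
|---|---|---|---|
| maple | 98.4 M·min | 69.8 % | 30.3 % |
| birch | 194 M·min | 49.2 % | 51.0 % |

By my reckoning, birch gains 21 points, more than the 5 points that counts as a change, so I charge birch. The forecast says 31 % for maple and 51 % for birch, and of the trend it rises “More nucleophile clearly raises conversion”.

The flask gives 27.2 % for maple and 47.1 % for birch; the trend is it rises, by 20 points.

    electrophile + nucleophile → acid set free + target (k = 0.00410 M⁻¹ min⁻¹)
    nucleophile + acid set free ⇌ protonated nucleophile, settled at all times (K = 12000 M⁻¹)
    nucleophile + target → over-reaction product (k = 0.00370 M⁻¹ min⁻¹)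

The dose counts the whole charge, while birch ends with 64.5 % of its nucleophile free. Read back from birch's end, the bite is 0.00327 M⁻¹ min⁻¹, less than the 0.00366 M⁻¹ min⁻¹ I carried.

In a neighbour flask, birch with 0.46 M of electrophile, the dose is unchanged, so the bite again gives 51.0 % reacted. The computed flask gives 42.1 %, with 47 % of its nucleophile free at the end.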